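D, the product asked about, is made from G by way of Q and is itself lost to X, so two flasks that differ in temperature can end on opposite sides of that loss.

- epsilon: G 10 mM; temperature 80 °C; time 30 h
- alpha: G 10 mM; temperature 105 °C; time 30 h

    D → X (k1 = 0.0095 h⁻¹, Ea1 = 125 kJ mol⁻¹)
    Q ⇌ D (K2 = 4.6, k2 = 0.039 h⁻¹, Ea2 = 107 kJ mol⁻¹, ΔH2 = −20.0 kJ mol⁻¹)
    G → Q (k3 = 0.018 h⁻¹, Ea3 = 125 kJ mol⁻¹)
    Q ⇌ Z (K4 = 2.6, k4 = 0.0055 h⁻¹, Ea4 = 120 kJ mol⁻¹, ΔH4 = −13.0 kJ mol⁻¹)
    G + Q → G.Q (k5 = 0.22 M⁻¹ h⁻¹, Ea5 = 67.0 kJ mol⁻¹)
    (constants at 80 °C)

- in percentages every species weighs as the G in it: one G.Q counts as two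
- at 80 °C the constants are as listed, elsewhere as the activation energies and enthalpies make them

* which of the two there is more of at the end, epsilon (X / D)
* which of the two there is more of at the end, alpha (X / D)
* final D, as a percentage of the G charged, in epsilon
* final D, as a percentage of the G charged, in alpha

The end state comes first: D → X has no way back, so D is a passing stock. How far a run has gone towards X is then a matter of rate. In epsilon the product of the two numbers below is 0.285; this is the drain number N, the rate constant kD of D → X times the time of the run. If a stock of D rises evenly from nothing, its mean member has stood for half the run, so X/D is N/2.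

In epsilon G starts to fall at 0.180 mM h⁻¹, which unslowed over the run would convert 54.0% of the charge. The fall of G slows this by a factor 0.773, the wait in Q by 0.480, the split of Q between D and Z by 0.876, and the drain by one minus N/2, 0.858. With the ways back and G.Q neglected, this reckoning ends epsilon at 15.0% D, and D leads.

In alpha kD rises by a factor 16.7, so N is 4.75. There the rate constant kG of G → Q is 0.300 h⁻¹. In alpha kD is 0.158 h⁻¹, and the half-life of D by this drain, 4.39 h, is shorter than the relaxation half-life of Q and Z, 5.58 h, so this reckoning does not put Z in equilibrium with Q and treats Z as a reservoir. In alpha the constants of Q → D, D → Q, Q → Z and Z → Q are 0.434 h⁻¹, 0.148 h⁻¹, 0.0820 h⁻¹ and 0.0423 h⁻¹. With D taken as steady, Q moves on towards X at 0.224 h⁻¹, so a share f of 0.268 of what passes through Q enters Z. Z then empties at kZ, the Z → Q constant times one minus f, which is 0.0309 h⁻¹, slower than the drain. Filling Z with f at about 3.33 h after the start, the reciprocal of kG, puts Z near 11.7% at the end of alpha. D that follows a feed falling at kZ stands at kZ/(kD − kZ) of Z, so this rough reckoning leaves 2.84% D in alpha, and X leads.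

The forecast chose D for epsilon and X for alpha, with D at 14.2% and 5.1%. The first figure lies below this reckoning's and the second above it. Its ground for epsilon was that “D is still building and has barely begun to drain to X”.

The simulation ends epsilon with D at 14.5% and X at 1.68%, a ratio X/D of 0.116 against N/2 of 0.142. It ends alpha with D at 5.10% and X at 77.7%. A neighbouring flask like alpha, kept at 90 °C, has N of 0.920, so N/2 is 0.460, which is below one and puts D ahead of X. That neighbouring flask ends with D at 33.2% and X at 18.1%, a ratio X/D of 0.546.

(All constants belong to no real substance; no experiment stands behind them.)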